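You asked for a number, so here is how I got mine.

common to all: free catalyst 2 mol%

| run | starting material | second substrate | coupling partner | protic impurity | remark |
|---|---|---|---|---|---|
| dawn | 27 mM | 1 equiv | 0.50 equiv | 19 mM | run made earlier |
| spring | 42 mM | 1 equiv | 0.50 equiv | 19 mM | run made earlier |
| flask | 19 mM | 1.00 equiv | 0.500 equiv | 19.0 mM |  |

- dawn (time / min: target / %, starting material / %): 0.333: 16.4, 82.5; 0.500: 21.3, 76.2; 0.833: 29.0, 69.9; 1.33: 33.8, 65.7; 2.50: 36.1, 63.2; 4.00: 34.8, 62.8
- spring (time / min: target / %, starting material / %): 0.333: 21.6, 76.7; 0.500: 27.4, 70.5; 0.833: 32.8, 65.8; 1.33: 36.0, 63.6; 2.50: 34.8, 63.1; 4.00: 35.1, 63.5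

(each reading ± 0.5 percentage points)

- the numbers in the tables scatter by 0.5 percentage points (one standard deviation)
- what is bound to the catalyst counts as converted

- factor on the rate of making target when 5.0% of the starting material are converted if coupling partner is charged twice over
- factor on the rate when 5.0% of the starting material are converted if free catalyst is charged at 10 mol% instead

In the dawn run at 0.500 min, target and starting material fell short of the charge by 2.5 percentage points, against a catalyst charge of 2 mol%. I read the gap as starting material bound to catalyst, which counts as converted, and I took the rate of making target to follow that bound amount.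

So I worked with the reach: in the flask at 2 mol% it came to 2.50, the conversion looked at divided by the catalyst charged. The crossing is a reach of one. Above it, the mark leaves room for the whole catalyst to be bound; below it, the mark is passed before the whole catalyst can be bound. At 10 mol% the reach fell to 0.500, because the catalyst charge is larger than the mark.

An equal bound share in both flasks gives a factor of 5.00. A fully bound 2 mol% catalyst against a bound amount equal to the mark gives 2.50. I committed to the middle of these on a ratio scale, 3.54.

Your forecast said 1.6 for doubling the partner and 3 for the richer catalyst, holding that at 10 mol% the conversion at the mark “is mostly catalyst still loading”. My factor was higher than yours.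

The simulation gave 1.50 for doubling and 4.07 for the richer catalyst, which lies above the reach, below 5.00, and above my 3.54.

second substrate + free catalyst ⇌ catalyst intermediate B (K = 118 M⁻¹, k = 22.5 M⁻¹ s⁻¹); starting material + free catalyst ⇌ catalyst intermediate A (K = 5580 M⁻¹, k = 50.8 M⁻¹ s⁻¹); coupling partner + catalyst intermediate B → free catalyst + second product (k = 101 M⁻¹ s⁻¹); coupling partner + catalyst intermediate A → free catalyst + target (k = 81.6 M⁻¹ s⁻¹); coupling partner + protic impurity → quenched reagent (k = 0.0446 M⁻¹ s⁻¹) The flask passed the mark at 0.106 min, making target at 7.54 mM min⁻¹. Catalyst intermediate A and coupling partner went on giving target while the partner lasted: at 0.500 min the partner stood at 51.4% of its charge and at 2.50 min at 1.59%, the limiting reagent, with target at 35.4%. At 5.00 min catalyst intermediate A held 95.6% of the catalyst, and target stood at 36.1%.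

The readings come from a simulation with made-up constants; noise was put on by code.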